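**Remarks on the chemistry**

- The target is the bibenzyl (1,2-diarylethane) shown by its SMILES string. Its name must therefore end in "-5-methoxybibenzyl"; a name ending in "benzyl" leaves out the two-carbon bridge to ring B.
- Rings B, C and D are carried as benzyl ethers instead of methyl ethers. The carbon skeletons of the key-step precursor 11 and product 13 and the bond formed are unchanged. The gain is that the hydrogenation which saturates the bridge also frees these three phenols, so the final demethylation has to act on ring A only, and not on four of five methyl ethers at once.

## Structural features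

The target is a bibenzyl. Ring A is a pentasubstituted benzene joined at C1 through a CH2–CH2 bridge to ring B (3-hydroxyphenyl) and at C2 and C6 through single CH2 groups to rings C and D (4-hydroxyphenyl). Ring A also carries a hydroxyl group at C3, a methoxy group at C5 and its only hydrogen at C4, so C1, C2 and C6 form a contiguous block of three carbon substituents. The molecule has no stereocentre and no stereogenic double bond; the stereo-elements met on the route (an E alkene in the bridge, transient sp3 centres) are erased before the end. The fragile groups are the four electron-rich phenols, which oxidise readily as phenoxides in air, and the doubly benzylic CH2 groups. The real difficulty is twofold: the crowded ring A, whose carbon substituents sit where electrophilic substitution of a simple resorcinol would not place them cleanly, and the single methyl group that must end on one of five phenolic oxygens. Apart from that methyl group, ring A is symmetric about the C1–C4 axis. The key step exploits this: C2–C3–C4–C5–C6 of ring A with both arylmethyl arms is the chain of a 1,7-diarylheptane-3,5-dione whose oxygens become those at C3 and C5, and C1 with its bridge is the carbonyl carbon of a cinnamoyl group, so one aldol bond between C2 and C1 closes ring A.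

## Logic of the disconnections

**16 to 15.** One O–CH3 bond on ring A is put back. In 15 a mirror plane runs through C1 and C4 of ring A, so the two methoxy groups are equivalent and it no longer matters which oxygen keeps the methyl group. The forward step must cleave one O–CH3 bond and then stop: the phenoxide formed on ring A has to shut down the second cleavage, and the phenols of rings B, C and D have to sit through it as inert phenoxides.

**15 to 14.** Three O–CH2Ph bonds are restored and two hydrogens are removed from the bridge, leaving a Cα=Cβ double bond. These changes are grouped because one hydrogenation undoes all of them. This gives a precursor whose only free functionality is the alkene. The forward step must saturate the alkene and cleave three aryl benzyl ethers without touching the aryl methyl ethers or the diarylmethane C–C bonds.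

**14 to 13.** The two O–CH3 bonds on ring A are cut. The free resorcinol is what an aldol aromatisation delivers, and methylating both oxygens avoids a statistical mono-alkylation. The forward step must give exhaustive O-alkylation and no C-alkylation at C4 of ring A.

**13 to 11 (through 12).** The C1–C2 bond of ring A is cut and the ring is opened to an acyclic 1,3,5-triketone. All six ring carbons and all three carbon substituents are then carried by one chain, and no aromatic substitution is needed. The forward step needs an aldol that wins over conjugate additions to the enone; the chain offers only one six-membered aldol fold because the carbon on the far side of the cinnamoyl carbonyl is vinylic.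

**11 to 6 and 9 (through 10).** The bond between the cinnamoyl carbonyl carbon and the benzyl-bearing carbon (C3–C4 of 11) is cut. It is an acyl–carbanion bond, and it divides the molecule into a symmetric diketone (rings C and D plus five carbons of ring A) and a three-carbon acyl unit (ring B, the bridge and C1 of ring A). The forward step must give acyl substitution at the carbonyl and not 1,4-addition, and must react at the outer α-carbon of the diketone and not at the central one.

**9 to 7 and 8.** The Cα=Cβ double bond is cut. Both pieces are commercial, and the olefination delivers the amide function needed for the acylation directly. The forward step should give the E alkene.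

**6 to 1 and two molecules of 2 (through 3, 4 and 5).** The two CH2–CH2 bonds next to the aryl groups (C1–C2 and C6–C7 of 6) are cut. The two arms are identical, so both can come from the same electrophile and the two methyl groups of one five-carbon diketone. The forward step demands that the second deprotonation occurs at the remaining methyl group and not at the newly formed methylene.

## Other disconnections considered

**Alternative 1:** The cuts are the ring A C1–Cα bond and the Cβ–C1′ bond to ring B; the two bridge carbons come from a vinyl group.

- Forward key step: the aryllithium generated from 3-bromo-1,5-dimethoxy-2,4-bis[(4-methoxyphenyl)methyl]benzene A1 would add to 2-ethenyl-4,4,5,5-tetramethyl-1,3,2-dioxaborolane A2 to give a boron ate complex. Zerovalent palladium formed from Pd(OAc)2 and a bisphosphine would insert into 3-methoxyphenyl trifluoromethanesulfonate A3. The resulting arylpalladium cation would trigger the 1,2-shift of the ring A aryl group from boron to Cα, and reductive elimination would form Cβ–C1′, giving the boronate A4.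
- In favour: it is a three-component convergence, it involves no Michael acceptor, and it forms the bridge directly at the saturated oxidation level. On that last point it is the better of the two plans, since the chosen route must hydrogenate a stilbene.
- Against: it presupposes ring A fully assembled as A1. Bromine there sits between the two benzyl groups, meta to both methoxy groups, where direct halogenation would not place it, so the hardest part of the target is left unsolved. The migrating aryl group is doubly ortho-substituted, lithium halide from the exchange can interfere with this type of coupling, and the C–B bond of A4 with its pointless stereocentre must then be exchanged for C–H.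
- Comparison: structurally the chosen plan builds ring A and its substituents from an open chain, whereas this one only decorates a finished ring A. Mechanistically a metallate shift is set against an aldol condensation; both close no new stereocentre that matters. In step count the endgame after A4 would be about as short as the chosen one, but the synthesis of A1 should make the whole longer.

**Alternative 2:** The cuts are the two CH2–aryl bonds to rings C and D.

- Forward key step: 3,5-dimethoxy-2,6-dimethylbenzaldehyde A5 would condense reversibly with an α-amino acid. The imine carboxylate would guide divalent palladium from Pd(OAc)2 to an ortho methyl C–H bond. Oxidative addition of 1-iodo-4-methoxybenzene A6 and reductive elimination would form the CH2–aryl bond. The same would happen on the second methyl group to give the aldehyde A7.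
- In favour: it uses the symmetry of ring A as the chosen plan does, it installs rings C and D in one operation, and it leaves an aldehyde at C1 for olefination with a ring B benzylic phosphonate. On modularity it is the better plan, since the aryl groups could be varied late. It is the equal of the chosen plan in that it converges on the same type of stilbene and the same endgame.
- Against: A5 is not trivial, because the formyl group lies between two methyl groups and meta to both methoxy groups, where direct formylation would not go. The arylation must stop at exactly one aryl group per methyl group, although each new diarylmethane CH2 is a more activated benzylic C–H within reach of the same palladacycle. It also needs a stoichiometric silver salt and a poorly reactive, electron-rich aryl iodide.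
- Comparison: mechanistically a twofold C–H activation with a demanding selectivity profile is set against one intramolecular aldol condensation. The preparation of A5, the arylation, the olefination and the endgame should not be shorter than the seven steps of the chosen route.

**Alternative 3:** The cuts are the ring A bonds C1–C6 and C4–C5.

- Forward key step: the enolate of methyl 3-(4-methoxyphenyl)propanoate A9 would add to the β-carbon of 3-[(4-methoxyphenyl)methyl]-6-(3-methoxyphenyl)hex-3-en-2-one A8. The methyl ketone enolate so formed would then acylate on the ester carbon, closing the cyclohexane-1,3-dione A10.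
- In favour: the bridge is saturated from the start, and a cyclohexane-1,3-dione can be converted into its mono enol ether and then dehydrogenated. That would give the ring A methoxy/hydroxy pattern directly, which is a better answer to the one-methyl problem than the methylation and demethylation of the chosen plan.
- Against: a simple ester enolate would have to add to a trisubstituted, α-branched enone that can also be deprotonated at its γ-carbon, so 1,2-addition and proton transfer compete. A8 itself needs a regioselective aldol condensation on the methylene side of a methyl ketone. A10 would arise as a mixture over three stereocentres that serve no purpose. Its aromatisation needs an oxidant or a high-temperature dehydrogenation in the presence of four electron-rich rings and benzylic CH2 groups.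
- Comparison: the chosen plan reaches the aromatic oxidation level by loss of water alone and passes through no stereoisomer mixture that has to be carried. The number of steps would be similar, but each carries more uncertainty.

Key step: step 4

## Route

**Step 1**
Reactants: 1 pentane-2,4-dione; 2 1-(benzyloxy)-4-(chloromethyl)benzene (two equivalents)
Product: 6 1,7-bis[4-(benzyloxy)phenyl]heptane-3,5-dione, via dilithium dianion of pentane-2,4-dione 3 (not isolated), via lithium enolate of the monoalkylated dione 4 (not isolated), via dilithium dianion of the monoalkylated dione 5 (not isolated)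
Conditions: LiN(iPr)2 (2.1 equiv), THF, 0 °C; 2 (1.0 equiv), 0 °C; LiN(iPr)2 (1.1 equiv), 0 °C; 2 (1.0 equiv), 0 °C to rt; aq. NH4Cl
Reagents that add atoms: none
Why: Terminal alkylation of a 1,3-diketone dianion, run twice in one flask: 3 reacts at its more basic terminal carbon, the enolate 4 is deprotonated again at the remaining methyl group (kinetically preferred over the new methylene) to give 5, and the second alkylation completes the symmetric diketone 6. No stereocentre is formed.

**Step 2**
Reactants: 7 3-(benzyloxy)benzaldehyde; 8 diethyl {2-[methoxy(methyl)amino]-2-oxoethyl}phosphonate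
Product: 9 (2E)-3-[3-(benzyloxy)phenyl]-N-methoxy-N-methylprop-2-enamide
Conditions: LiCl, DBU, MeCN, rt
Reagents that add atoms: none
Why: Horner–Wadsworth–Emmons olefination under Masamune–Roush conditions; the stabilised phosphonate carbanion should give the E alkene, and the aryl benzyl ether is inert to the mild amine base.

**Step 3**
Reactants: 6 1,7-bis[4-(benzyloxy)phenyl]heptane-3,5-dione; 9 (2E)-3-[3-(benzyloxy)phenyl]-N-methoxy-N-methylprop-2-enamide
Product: 11 (1E)-1-[3-(benzyloxy)phenyl]-9-[4-(benzyloxy)phenyl]-4-{[4-(benzyloxy)phenyl]methyl}non-1-ene-3,5,7-trione, via dilithium dianion of the diketone 10 (not isolated)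
Conditions: LiN(iPr)2 (2.1 equiv), THF, −78 to 0 °C; 9, −78 to −20 °C; cold aq. NH4Cl
Reagents that add atoms: none
Why: Acylation of a 1,3-diketone dianion at its outer carbanion by a Weinreb amide: the hard α′-carbanion of 10 attacks the amide carbonyl, and the chelated tetrahedral adduct persists until the quench, which prevents over-addition and proton exchange with the acidic product. The new centre at C4 of 11 is formed racemic and is erased in step 4.

**Step 4**
Reactants: 11 (1E)-1-[3-(benzyloxy)phenyl]-9-[4-(benzyloxy)phenyl]-4-{[4-(benzyloxy)phenyl]methyl}non-1-ene-3,5,7-trione
Product: 13 4,6-bis{[4-(benzyloxy)phenyl]methyl}-5-{(E)-2-[3-(benzyloxy)phenyl]ethenyl}benzene-1,3-diol, via cyclic aldol adduct 12 (not isolated)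
Conditions: KOH (2 M aq., excess), MeOH–THF, Ar, high dilution, 0 to 45 °C; then 1 M HCl
Reagents that add atoms: none
Why: Hydroxide equilibrates the enolates of 11, and the small share that is deprotonated at C8 adds to the C3 ketone in an intramolecular aldol reaction that forms the C3–C8 bond (C1–C2 of ring A) and gives the β-hydroxy dione 12. This closes the only ring of the step, ring A, in a 6-(enolendo)-exo-trig mode, which is stereoelectronically favoured. E1cB loss of water from 12 and enolisation of the C5 and C7 carbonyls then give the aromatic resorcinol 13, so that the sequence ends irreversibly. The closest known reaction type is the base-mediated aldol cyclisation of 1,3,5-triketones to 5-substituted resorcinols, the laboratory counterpart of stilbene synthase folding. No stereocentre has to be controlled: C4 of 11 and the three centres of 12 are transient and vanish on aromatisation, and the E double bond is not touched. Regioselectivity is secured by the substrate, because C2 is vinylic and cannot enolise, which leaves C8 onto C3 as the only six-membered aldol fold. Chemoselectivity over oxa-Michael addition of an enol oxygen and Michael addition of C6 to C1 is needed; both additions are reversible by E1cB under protic basic conditions, whereas aromatisation is not, so a hydroxide base at moderate temperature and high dilution should funnel the material into 13, while acid, which would lead to a 4-pyranone, is kept out until the quench. The product 13 has a mirror plane through C2 and C5 of its ring, which makes its two hydroxyl groups equivalent for the steps that follow.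

**Step 5**
Reactants: 13 4,6-bis{[4-(benzyloxy)phenyl]methyl}-5-{(E)-2-[3-(benzyloxy)phenyl]ethenyl}benzene-1,3-diol
Product: 14 2,4-bis{[4-(benzyloxy)phenyl]methyl}-3-{(E)-2-[3-(benzyloxy)phenyl]ethenyl}-1,5-dimethoxybenzene
Conditions: MeI, K2CO3, DMF, rt
Reagents that add atoms: iodomethane, CI
Why: Williamson ether synthesis; the two equivalent phenoxides react with iodomethane by SN2, and a carbonate base in a polar aprotic solvent favours O-alkylation over C-alkylation at the ring carbon between the two oxygens.

**Step 6**
Reactants: 14 2,4-bis{[4-(benzyloxy)phenyl]methyl}-3-{(E)-2-[3-(benzyloxy)phenyl]ethenyl}-1,5-dimethoxybenzene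
Product: 15 3-(2-{2,6-bis[(4-hydroxyphenyl)methyl]-3,5-dimethoxyphenyl}ethyl)phenol
Conditions: H2 (1 atm), Pd/C, EtOAc–MeOH, rt
Reagents that add atoms: none
Why: Heterogeneous catalytic hydrogenation; Pd/C should saturate the stilbene double bond and cleave the three aryl benzyl ethers by hydrogenolysis in the same operation, while aryl methyl ethers and diarylmethane C–C bonds are inert. No stereocentre results.

**Step 7**
Reactants: 15 3-(2-{2,6-bis[(4-hydroxyphenyl)methyl]-3,5-dimethoxyphenyl}ethyl)phenol
Product: 16 2,4-bis[(4-hydroxyphenyl)methyl]-3-[2-(3-hydroxyphenyl)ethyl]-5-methoxyphenol (the target)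
Conditions: NaSEt (8 equiv), DMF, 140 °C; then 1 M HCl
Reagents that add atoms: none
Why: Nucleophilic demethylation of an aryl methyl ether by a thiolate (SN2 at the methyl carbon); the two methoxy groups of 15 are equivalent by symmetry, and once one is cleaved the ring A phenoxide makes that ring a far poorer leaving group for a second cleavage, so the reaction should stop at the monomethyl ether. The phenols of rings B, C and D are present as inert phenoxides.

## Compound list

1 | pentane-2,4-dione | CC(=O)CC(C)=O | starting material
2 | 1-(benzyloxy)-4-(chloromethyl)benzene | ClCc1ccc(OCc2ccccc2)cc1 | starting material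
3 | dilithium dianion of pentane-2,4-dione (formed in the flask, step 1) | [Li+].[Li+].C=C([O-])C=C(C)[O-] | intermediate
4 | lithium enolate of 6-[4-(benzyloxy)phenyl]hexane-2,4-dione (formed in the flask, step 1) | [Li+].CC([O-])=CC(=O)CCc1ccc(OCc2ccccc2)cc1 | intermediate
5 | dilithium dianion of 6-[4-(benzyloxy)phenyl]hexane-2,4-dione (formed in the flask, step 1) | [Li+].[Li+].C=C([O-])C=C([O-])CCc1ccc(OCc2ccccc2)cc1 | intermediate
6 | 1,7-bis[4-(benzyloxy)phenyl]heptane-3,5-dione | O=C(CCc1ccc(OCc2ccccc2)cc1)CC(=O)CCc1ccc(OCc2ccccc2)cc1 | intermediate
7 | 3-(benzyloxy)benzaldehyde | O=Cc1cccc(OCc2ccccc2)c1 | starting material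
8 | diethyl {2-[methoxy(methyl)amino]-2-oxoethyl}phosphonate | CCOP(=O)(OCC)CC(=O)N(C)OC | starting material
9 | (2E)-3-[3-(benzyloxy)phenyl]-N-methoxy-N-methylprop-2-enamide | CON(C)C(=O)/C=C/c1cccc(OCc2ccccc2)c1 | intermediate
10 | dilithium dianion of 1,7-bis[4-(benzyloxy)phenyl]heptane-3,5-dione, deprotonated at C2 and C4 (formed in the flask, step 3) | [Li+].[Li+].[O-]C(=CCc1ccc(OCc2ccccc2)cc1)C=C([O-])CCc1ccc(OCc2ccccc2)cc1 | intermediate
11 | (1E)-1-[3-(benzyloxy)phenyl]-9-[4-(benzyloxy)phenyl]-4-{[4-(benzyloxy)phenyl]methyl}non-1-ene-3,5,7-trione (racemic at C4, largely enolised) | O=C(/C=C/c1cccc(OCc2ccccc2)c1)C(Cc1ccc(OCc2ccccc2)cc1)C(=O)CC(=O)CCc1ccc(OCc2ccccc2)cc1 | intermediate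
12 | 4,6-bis{[4-(benzyloxy)phenyl]methyl}-5-{(E)-2-[3-(benzyloxy)phenyl]ethenyl}-5-hydroxycyclohexane-1,3-dione (diastereomer mixture, formed in the flask, step 4) | OC1(/C=C/c2cccc(OCc3ccccc3)c2)C(Cc2ccc(OCc3ccccc3)cc2)C(=O)CC(=O)C1Cc1ccc(OCc2ccccc2)cc1 | intermediate
13 | 4,6-bis{[4-(benzyloxy)phenyl]methyl}-5-{(E)-2-[3-(benzyloxy)phenyl]ethenyl}benzene-1,3-diol | Oc1cc(O)c(Cc2ccc(OCc3ccccc3)cc2)c(/C=C/c2cccc(OCc3ccccc3)c2)c1Cc1ccc(OCc2ccccc2)cc1 | intermediate
14 | 2,4-bis{[4-(benzyloxy)phenyl]methyl}-3-{(E)-2-[3-(benzyloxy)phenyl]ethenyl}-1,5-dimethoxybenzene | COc1cc(OC)c(Cc2ccc(OCc3ccccc3)cc2)c(/C=C/c2cccc(OCc3ccccc3)c2)c1Cc1ccc(OCc2ccccc2)cc1 | intermediate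
15 | 3-(2-{2,6-bis[(4-hydroxyphenyl)methyl]-3,5-dimethoxyphenyl}ethyl)phenol | COc1cc(OC)c(Cc2ccc(O)cc2)c(CCc2cccc(O)c2)c1Cc1ccc(O)cc1 | intermediate
16 | 2,4-bis[(4-hydroxyphenyl)methyl]-3-[2-(3-hydroxyphenyl)ethyl]-5-methoxyphenol (3,3'-dihydroxy-2,6-bis(p-hydroxybenzyl)-5-methoxybibenzyl) | COc1cc(O)c(Cc2ccc(O)cc2)c(CCc2cccc(O)c2)c1Cc1ccc(O)cc1 | target

## Step count and risks

Total step count: 7. Longest linear sequence: 6 steps (steps 1, 3, 4, 5, 6 and 7); step 2 is a one-step side branch.

**Step 4 (key step).** The most likely failure is diversion of the triketone into conjugate-addition manifolds before the aldol closure can occur. An enol oxygen or the central C6 carbon can add to the cinnamoyl β-carbon within the molecule or between molecules, and C6 is far more acidic than C8. The carbonyl to be attacked is also flanked by a benzyl-bearing carbon, which slows the closure. Hydroxide may in addition cleave the cinnamoyl group by retro-Claisen attack.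

The fallback closes ring A on a carbonyl that carries no alkene and attaches ring B afterwards. It sets out from 6 and comes back at 14.
- The dianion 10 is acylated with ethyl diethoxyacetate (one further equivalent of LiN(iPr)2) to give the triketone acetal 8-[4-(benzyloxy)phenyl]-3-{[4-(benzyloxy)phenyl]methyl}-1,1-diethoxyoctane-2,4,6-trione F1. Its acetal carbon is not a useful enolisation site, and it has no Michael acceptor.
- The same hydroxide aldol aromatisation should give 4,6-bis{[4-(benzyloxy)phenyl]methyl}-5-(diethoxymethyl)benzene-1,3-diol F2.
- MeI and K2CO3 give 2,4-bis{[4-(benzyloxy)phenyl]methyl}-3-(diethoxymethyl)-1,5-dimethoxybenzene F3.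
- Mild aqueous acid unmasks 2,6-bis{[4-(benzyloxy)phenyl]methyl}-3,5-dimethoxybenzaldehyde F4.
- Horner–Wadsworth–Emmons olefination of F4 with diethyl {[3-(benzyloxy)phenyl]methyl}phosphonate F5 and KOtBu in THF should give the E stilbene 14. F5 is made by an Arbuzov reaction of 1-(benzyloxy)-3-(bromomethyl)benzene with P(OEt)3.

**Step 3.** The most likely failure is 1,4-addition of the dianion to the unsaturated amide in place of acyl substitution, because the β-carbon is unhindered and the attacking carbanion is secondary. Base-induced breakdown of the N-methoxy amide is a second risk.

The fallback replaces the acylation by an aldol addition and an oxidation. It sets out from 6 and 9 and comes back at 11.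
- 9 is reduced with iBu2AlH at −78 °C to (2E)-3-[3-(benzyloxy)phenyl]prop-2-enal F6.
- The dianion 10 should add to the aldehyde carbon of F6 at −78 °C to give (1E)-1-[3-(benzyloxy)phenyl]-9-[4-(benzyloxy)phenyl]-4-{[4-(benzyloxy)phenyl]methyl}-3-hydroxynon-1-ene-5,7-dione F7 as a diastereomer mixture.
- Oxidation of the allylic alcohol with MnO2 in CH2Cl2 gives 11.

**Step 1.** The most likely failure is imperfect site selection in the second deprotonation (new methylene against remaining methyl), together with over-alkylation at the central carbon and self-condensation of the electron-rich benzylic chloride. The result would be a mixture of isomeric and polyalkylated diketones.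

The fallback builds the two arms by condensation and not by alkylation. It sets out from 1 and comes back at 6.
- A boron-templated double aldol condensation of 1 with 4-(benzyloxy)benzaldehyde (B2O3, B(OnBu)3, nBuNH2, EtOAc, then dilute HCl) gives (1E,6E)-1,7-bis[4-(benzyloxy)phenyl]hepta-1,6-diene-3,5-dione F8.
- Hydrogenation of its two C=C bonds over Pd/C poisoned with 2,2'-bipyridyl, conditions under which aryl benzyl ethers are expected to persist, gives 6.

**Step 7.** The most likely failure is loss of both ring A methyl groups if the phenoxide does not slow the second cleavage enough at the temperature needed for the first. Incomplete conversion is the opposite risk, and the polyphenoxide may degrade oxidatively in hot DMF.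

The fallback avoids any demethylation. It sets out from 13 and comes back at 16.
- 13 is treated with one equivalent of MeI and K2CO3. The monomethyl ether 2,4-bis{[4-(benzyloxy)phenyl]methyl}-3-{(E)-2-[3-(benzyloxy)phenyl]ethenyl}-5-methoxyphenol F9 is separated from recovered 13 and from 14, both of which can be recycled.
- Hydrogenation of F9 over Pd/C as in step 6 gives 16 directly.
- This is one step shorter, but it is statistical in the methylation.

## Further compounds

F1 | step 4 | 8-[4-(benzyloxy)phenyl]-3-{[4-(benzyloxy)phenyl]methyl}-1,1-diethoxyoctane-2,4,6-trione (racemic) | CCOC(OCC)C(=O)C(Cc1ccc(OCc2ccccc2)cc1)C(=O)CC(=O)CCc1ccc(OCc2ccccc2)cc1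
F2 | step 4 | 4,6-bis{[4-(benzyloxy)phenyl]methyl}-5-(diethoxymethyl)benzene-1,3-diol | CCOC(OCC)c1c(Cc2ccc(OCc3ccccc3)cc2)c(O)cc(O)c1Cc1ccc(OCc2ccccc2)cc1
F3 | step 4 | 2,4-bis{[4-(benzyloxy)phenyl]methyl}-3-(diethoxymethyl)-1,5-dimethoxybenzene | CCOC(OCC)c1c(Cc2ccc(OCc3ccccc3)cc2)c(OC)cc(OC)c1Cc1ccc(OCc2ccccc2)cc1
F4 | step 4 | 2,6-bis{[4-(benzyloxy)phenyl]methyl}-3,5-dimethoxybenzaldehyde | O=Cc1c(Cc2ccc(OCc3ccccc3)cc2)c(OC)cc(OC)c1Cc1ccc(OCc2ccccc2)cc1
F5 | step 4 | diethyl {[3-(benzyloxy)phenyl]methyl}phosphonate | CCOP(=O)(OCC)Cc1cccc(OCc2ccccc2)c1
F6 | step 3 | (2E)-3-[3-(benzyloxy)phenyl]prop-2-enal | O=C/C=C/c1cccc(OCc2ccccc2)c1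
F7 | step 3 | (1E)-1-[3-(benzyloxy)phenyl]-9-[4-(benzyloxy)phenyl]-4-{[4-(benzyloxy)phenyl]methyl}-3-hydroxynon-1-ene-5,7-dione (diastereomer mixture) | OC(/C=C/c1cccc(OCc2ccccc2)c1)C(Cc1ccc(OCc2ccccc2)cc1)C(=O)CC(=O)CCc1ccc(OCc2ccccc2)cc1
F8 | step 1 | (1E,6E)-1,7-bis[4-(benzyloxy)phenyl]hepta-1,6-diene-3,5-dione | O=C(/C=C/c1ccc(OCc2ccccc2)cc1)CC(=O)/C=C/c1ccc(OCc2ccccc2)cc1
F9 | step 7 | 2,4-bis{[4-(benzyloxy)phenyl]methyl}-3-{(E)-2-[3-(benzyloxy)phenyl]ethenyl}-5-methoxyphenol | COc1cc(O)c(Cc2ccc(OCc3ccccc3)cc2)c(/C=C/c2cccc(OCc3ccccc3)c2)c1Cc1ccc(OCc2ccccc2)cc1
A1 | alternative 1 | 3-bromo-1,5-dimethoxy-2,4-bis[(4-methoxyphenyl)methyl]benzene | COc1cc(OC)c(Cc2ccc(OC)cc2)c(Br)c1Cc1ccc(OC)cc1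
A2 | alternative 1 | 2-ethenyl-4,4,5,5-tetramethyl-1,3,2-dioxaborolane | C=CB1OC(C)(C)C(C)(C)O1
A3 | alternative 1 | 3-methoxyphenyl trifluoromethanesulfonate | COc1cccc(OS(=O)(=O)C(F)(F)F)c1
A4 | alternative 1 | 2-{1-[3,5-dimethoxy-2,6-bis(4-methoxybenzyl)phenyl]-2-(3-methoxyphenyl)ethyl}-4,4,5,5-tetramethyl-1,3,2-dioxaborolane (racemic) | COc1cc(OC)c(Cc2ccc(OC)cc2)c(C(Cc2cccc(OC)c2)B2OC(C)(C)C(C)(C)O2)c1Cc1ccc(OC)cc1
A5 | alternative 2 | 3,5-dimethoxy-2,6-dimethylbenzaldehyde | COc1cc(OC)c(C)c(C=O)c1C
A6 | alternative 2 | 1-iodo-4-methoxybenzene | COc1ccc(I)cc1
A7 | alternative 2 | 3,5-dimethoxy-2,6-bis(4-methoxybenzyl)benzaldehyde | COc1cc(OC)c(Cc2ccc(OC)cc2)c(C=O)c1Cc1ccc(OC)cc1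
A8 | alternative 3 | 3-[(4-methoxyphenyl)methyl]-6-(3-methoxyphenyl)hex-3-en-2-one (alkene geometry not specified) | CC(=O)C(Cc1ccc(OC)cc1)=CCCc1cccc(OC)c1
A9 | alternative 3 | methyl 3-(4-methoxyphenyl)propanoate | COC(=O)CCc1ccc(OC)cc1
A10 | alternative 3 | 4,6-bis(4-methoxybenzyl)-5-[2-(3-methoxyphenyl)ethyl]cyclohexane-1,3-dione (diastereomer mixture) | O=C1CC(=O)C(Cc2ccc(OC)cc2)C(CCc2cccc(OC)c2)C1Cc1ccc(OC)cc1
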